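**Plan**

1. Target numbering used below: O1–O2–C3(Me, side chain)–C4H2–C4a(Me)–O5–C6(=O)–C7H2–C7a(OH); C4a–C7a is the bond shared by the dioxane ring and the lactone ring.
2. Retrosynthesis: C7–C7a and O1–C7a are cut in one operation, opening both rings to an acyclic α-acetoxy methyl ester that carries a tertiary silyl peroxide. Then O2–C3 (to a 1,1-disubstituted alkene), C4–C4a (methyl ketone enolsilane + methyl pyruvate), the side-chain CH–CH3 bond (enone + MeMgBr) and the vinyl–benzyl bond (alkyne carboalumination/benzylation).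
3. Enabling feature: C7a is an acyl carbon in disguise, β to the lactone carbonyl C6 through C7. The lactone ring is therefore a 5,5-disubstituted tetronic acid whose C4 ketone is masked as a 1,2-dioxan-3-ol by the hydroperoxide on C3. An acetate-onto-ester Claisen closure followed by peroxide capture copies the presumed polyketide chain extension and peroxide capture.
4. Forward: side chain (steps 1–4), C4a by pyruvate aldol (5–6), alkene and acetate (7–8), peroxide (9), then in one flask the lactone ring by C–C closure and the dioxane ring by hemiketalisation (10).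
5. Stereochemistry: E-alkene from syn carboalumination; side-chain methyl centre from copper/Josiphos conjugate methylation; C4a from the copper/bis(oxazoline) pyruvate aldol; C7a from cis ring fusion under thermodynamic control. C3 arises without facial control in O2 capture and is secured by separating the two epimers at the silyl peroxide stage.

Key step: step 10

Remark: the bicyclic peroxyhemiketal is taken to be the resting ring-chain tautomer of the hydroperoxy tetronic acid, as in the natural product.
Remark: in step 4 the Josiphos enantiomer is the one that delivers the 4R ketone; its mirror image is equally available.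

**Route**

Step 1
Reactants: 1 hex-5-yn-1-ol; 2 benzyl bromide
Product: 4 (E)-5-methyl-7-phenylhept-5-en-1-ol, via alkenylalane 3 (not isolated)
Conditions: Me3Al (3 equiv), Cp2ZrCl2 (0.25 equiv), CH2Cl2, 0 °C to rt; then 2, Pd(PPh3)4 (5 mol %), THF, rt; aq. HCl work-up
Reagents that add atoms: trimethylaluminium C[Al](C)C
Why: Zirconium-catalysed Negishi carboalumination adds methyl and aluminium syn across the terminal alkyne with aluminium at the terminus, and the palladium-catalysed Negishi-type coupling of alkenylalane 3 with the benzyl halide proceeds with retention, so the E-trisubstituted alkene is fixed here.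

Step 2
Reactants: 4 (E)-5-methyl-7-phenylhept-5-en-1-ol
Product: 5 (E)-5-methyl-7-phenylhept-5-enal
Conditions: PhI(OAc)2, TEMPO (10 mol %), CH2Cl2, rt
Reagents that add atoms: none
Why: TEMPO/oxoammonium oxidation with PhI(OAc)2 as terminal oxidant stops at the aldehyde and does not touch the trisubstituted alkene or the allylic–benzylic CH2.

Step 3
Reactants: 5 (E)-5-methyl-7-phenylhept-5-enal; 6 1-(triphenylphosphoranylidene)propan-2-one
Product: 7 (3E,8E)-8-methyl-10-phenyldeca-3,8-dien-2-one
Conditions: CH2Cl2, 40 °C
Reagents that add atoms: none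
Why: Wittig olefination with the stabilised acetonyl ylide should give the E-enone.

Step 4
Reactants: 7 (3E,8E)-8-methyl-10-phenyldeca-3,8-dien-2-one
Product: 8 (4R,8E)-4,8-dimethyl-10-phenyldec-8-en-2-one
Conditions: MeMgBr, CuBr·SMe2 (5 mol %), Josiphos ligand (6 mol %), t-BuOMe, −75 °C; aq. NH4Cl
Reagents that add atoms: methylmagnesium bromide C[Mg]Br
Why: Copper-catalysed asymmetric conjugate addition of the Grignard reagent to a linear E-alk-3-en-2-one, a well-precedented substrate class for CuBr/Josiphos, in which the chiral diphosphine–copper complex selects the enone face and so sets C4 as R.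

Step 5
Reactants: 8 (4R,8E)-4,8-dimethyl-10-phenyldec-8-en-2-one
Product: 10 trimethyl{[(4R,8E)-4,8-dimethyl-10-phenyldeca-1,8-dien-2-yl]oxy}silane, via lithium enolate 9 (not isolated)
Conditions: LiN(i-Pr)2, THF, −78 °C; then Me3SiCl, Et3N, −78 °C to 0 °C
Reagents that add atoms: chlorotrimethylsilane C[Si](C)(C)Cl
Why: Kinetic enolisation of the methyl ketone at the unhindered methyl group by the bulky amide at −78 °C and O-silylation (kinetic enolate trapping) should give the terminal silyl enol ether.

Step 6
Reactants: 10 trimethyl{[(4R,8E)-4,8-dimethyl-10-phenyldeca-1,8-dien-2-yl]oxy}silane; 11 methyl pyruvate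
Product: 13 methyl (2R,6R,10E)-2-hydroxy-2,6,10-trimethyl-4-oxo-12-phenyldodec-10-enoate, via silyl ether 12 (not isolated)
Conditions: Cu(OTf)2 (10 mol %), (R,R)-t-Bu-box [2,2'-(propane-2,2-diyl)bis((4R)-4-tert-butyl-4,5-dihydrooxazole)] (11 mol %), THF, −78 °C; then 1 M HCl, THF, rt
Reagents that add atoms: none
Why: Copper–bis(oxazoline)-catalysed Mukaiyama aldol addition to a pyruvate ester: 11 chelates copper through both carbonyl oxygens, a tert-butyl group of the (R,R)-ligand shields one face of the ketone and the enolsilane adds to the other, which sets the tertiary carbinol C2 as R (the mirror image of the S adducts known for the S,S-ligand).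

Step 7
Reactants: 13 methyl (2R,6R,10E)-2-hydroxy-2,6,10-trimethyl-4-oxo-12-phenyldodec-10-enoate
Product: 14 methyl (2R,6R,10E)-2-hydroxy-2,6,10-trimethyl-4-methylidene-12-phenyldodec-10-enoate
Conditions: Zn, CH2Br2, TiCl4 (reagent pre-formed in THF), CH2Cl2, 0 °C to rt
Reagents that add atoms: dibromomethane BrCBr
Why: Takai–Lombardo methylenation: the non-basic CH2(ZnBr)2/TiCl4 reagent methylenates the ketone but not the ester and avoids the retro-aldol cleavage that a basic ylide would provoke in this tertiary β-hydroxy ketone.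

Step 8
Reactants: 14 methyl (2R,6R,10E)-2-hydroxy-2,6,10-trimethyl-4-methylidene-12-phenyldodec-10-enoate
Product: 15 methyl (2R,6R,10E)-2-(acetyloxy)-2,6,10-trimethyl-4-methylidene-12-phenyldodec-10-enoate
Conditions: Ac2O, DMAP, Et3N, CH2Cl2, rt to 40 °C
Reagents that add atoms: acetic anhydride CC(=O)OC(C)=O
Why: DMAP-catalysed acyl transfer (nucleophilic catalysis) acetylates the hindered tertiary α-hydroxy ester under basic conditions that leave the 1,1-disubstituted alkene in place, installing the two-carbon nucleophile of step 10.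

Step 9
Reactants: 15 methyl (2R,6R,10E)-2-(acetyloxy)-2,6,10-trimethyl-4-methylidene-12-phenyldodec-10-enoate
Product: 16 methyl (2R,4R,6R,10E)-2-(acetyloxy)-2,4,6,10-tetramethyl-12-phenyl-4-[(triethylsilyl)peroxy]dodec-10-enoate
Conditions: Co(thd)2 (thd = 2,2,6,6-tetramethylheptane-3,5-dionate, 5 mol %), O2 (1 atm), Et3SiH, ClCH2CH2Cl, rt; preparative HPLC
Reagents that add atoms: dioxygen O=O; triethylsilane CC[SiH](CC)CC
Why: Mukaiyama–Isayama hydroperoxysilylation: hydrogen-atom transfer from a cobalt hydride to the CH2 terminus of the 1,1-disubstituted alkene (expected to be faster than to the trisubstituted alkene) gives the tertiary radical, which captures O2 and is silylated by Et3SiH; with no stereocentre nearer than the β positions both faces of the radical should react, so the (4R) silyl peroxide 16 is expected alongside its (4S) epimer and is obtained as the single diastereomer by preparative HPLC of the pair.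

Step 10
Reactants: 16 methyl (2R,4R,6R,10E)-2-(acetyloxy)-2,4,6,10-tetramethyl-12-phenyl-4-[(triethylsilyl)peroxy]dodec-10-enoate
Product: 19 (3R,4aR,7aR)-7a-hydroxy-3,4a-dimethyl-3-[(2R,6E)-2,6-dimethyl-8-phenyloct-6-en-1-yl]tetrahydro-3H-furo[3,2-c][1,2]dioxin-6(4H)-one, via lithium tetronate 17 (not isolated), via hydroperoxy tetronic acid 18 (not isolated)
Conditions: LiN(SiMe3)2 (2.5 equiv), THF, −78 °C to 0 °C; then 1 M aq. HCl, THF, 0 °C to rt
Reagents that add atoms: none
Why: Dieckmann (intramolecular Claisen) condensation: the base can deprotonate only the acetate, because C2 of the ester is quaternary, and the enolate attacks the neighbouring methyl ester in a 5-(enolendo)-exo-trig closure (the standard mode of tetronic acid formation from α-acyloxy esters) and expels methoxide to give lithium tetronate 17, so the lactone ring is closed by this C–C bond. Acidification protonates the tetronate and cleaves the O–Si bond of the silyl peroxide; the tertiary hydroperoxide of 18 then adds 6-exo-trig to the C4 carbonyl of the furan-2,4-dione tautomer (formally a conjugate addition to the 4-hydroxybutenolide) and closes the dioxane ring as the cyclic peroxyhemiketal. The closest known reaction types are the tetronic acid synthesis from α-acetoxy esters and the spontaneous cyclisation of γ-hydroperoxy ketones to 1,2-dioxan-3-ols. The only new stereocentre, C7a, is set by the ring fusion: the three-atom tether from the quaternary lactone carbon can reach only the carbonyl face cis to itself, so the hydroxyl ends cis to the angular methyl (R), and the closure is reversible and therefore under thermodynamic control. The step needs C-acylation to outrun attack on the peroxide, which the five-membered closure geometry and the absence of hydrogen on the peroxide carbon (no base-induced O–O fragmentation) should secure. It also needs the ring-chain equilibrium to lie on the closed side, which the two quaternary ring carbons (gem-dialkyl effect) and the high carbonyl affinity of hydroperoxides favour.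

**Compound list**

1 | hex-5-yn-1-ol | C#CCCCCO | starting material
2 | benzyl bromide | BrCc1ccccc1 | starting material
3 | dimethyl[(1E)-6-(dimethylalumanyloxy)-2-methylhex-1-en-1-yl]alane (alkenylalane) | C/C(=C\[Al](C)C)CCCCO[Al](C)C | intermediate
4 | (E)-5-methyl-7-phenylhept-5-en-1-ol | C/C(=C\Cc1ccccc1)CCCCO | intermediate
5 | (E)-5-methyl-7-phenylhept-5-enal | C/C(=C\Cc1ccccc1)CCCC=O | intermediate
6 | 1-(triphenylphosphoranylidene)propan-2-one | CC(=O)C=P(c1ccccc1)(c1ccccc1)c1ccccc1 | starting material
7 | (3E,8E)-8-methyl-10-phenyldeca-3,8-dien-2-one | C/C(=C\Cc1ccccc1)CCC/C=C/C(C)=O | intermediate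
8 | (4R,8E)-4,8-dimethyl-10-phenyldec-8-en-2-one | C/C(=C\Cc1ccccc1)CCC[C@@H](C)CC(C)=O | intermediate
9 | lithium (4R,8E)-4,8-dimethyl-10-phenyldeca-1,8-dien-2-olate (lithium enolate) | C/C(=C\Cc1ccccc1)CCC[C@@H](C)CC(=C)O[Li] | intermediate
10 | trimethyl{[(4R,8E)-4,8-dimethyl-10-phenyldeca-1,8-dien-2-yl]oxy}silane | C/C(=C\Cc1ccccc1)CCC[C@@H](C)CC(=C)O[Si](C)(C)C | intermediate
11 | methyl pyruvate | CC(=O)C(=O)OC | starting material
12 | methyl (2R,6R,10E)-2,6,10-trimethyl-4-oxo-12-phenyl-2-[(trimethylsilyl)oxy]dodec-10-enoate (silyl ether) | C/C(=C\Cc1ccccc1)CCC[C@@H](C)CC(=O)C[C@@](C)(O[Si](C)(C)C)C(=O)OC | intermediate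
13 | methyl (2R,6R,10E)-2-hydroxy-2,6,10-trimethyl-4-oxo-12-phenyldodec-10-enoate | C/C(=C\Cc1ccccc1)CCC[C@@H](C)CC(=O)C[C@@](C)(O)C(=O)OC | intermediate
14 | methyl (2R,6R,10E)-2-hydroxy-2,6,10-trimethyl-4-methylidene-12-phenyldodec-10-enoate | C/C(=C\Cc1ccccc1)CCC[C@@H](C)CC(=C)C[C@@](C)(O)C(=O)OC | intermediate
15 | methyl (2R,6R,10E)-2-(acetyloxy)-2,6,10-trimethyl-4-methylidene-12-phenyldodec-10-enoate | C/C(=C\Cc1ccccc1)CCC[C@@H](C)CC(=C)C[C@@](C)(OC(C)=O)C(=O)OC | intermediate
16 | methyl (2R,4R,6R,10E)-2-(acetyloxy)-2,4,6,10-tetramethyl-12-phenyl-4-[(triethylsilyl)peroxy]dodec-10-enoate | C/C(=C\Cc1ccccc1)CCC[C@@H](C)C[C@@](C)(OO[Si](CC)(CC)CC)C[C@@](C)(OC(C)=O)C(=O)OC | intermediate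
17 | lithium (2R)-2-methyl-5-oxo-2-{(2R,4R,8E)-2,4,8-trimethyl-10-phenyl-2-[(triethylsilyl)peroxy]dec-8-en-1-yl}-2,5-dihydrofuran-3-olate (lithium tetronate) | [Li+].C/C(=C\Cc1ccccc1)CCC[C@@H](C)C[C@@](C)(OO[Si](CC)(CC)CC)C[C@@]1(C)OC(=O)C=C1[O-] | intermediate
18 | (5R)-5-[(2R,4R,8E)-2-hydroperoxy-2,4,8-trimethyl-10-phenyldec-8-en-1-yl]-4-hydroxy-5-methylfuran-2(5H)-one (hydroperoxy tetronic acid) | C/C(=C\Cc1ccccc1)CCC[C@@H](C)C[C@@](C)(OO)C[C@@]1(C)OC(=O)C=C1O | intermediate
19 | (3R,4aR,7aR)-7a-hydroxy-3,4a-dimethyl-3-[(2R,6E)-2,6-dimethyl-8-phenyloct-6-en-1-yl]tetrahydro-3H-furo[3,2-c][1,2]dioxin-6(4H)-one (cis-fused 1,2-dioxane/γ-lactone peroxyhemiketal) | C/C(=C\Cc1ccccc1)CCC[C@@H](C)C[C@]1(C)C[C@@]2(C)OC(=O)C[C@@]2(O)OO1 | target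

**Step count and risks**

Total steps: 10. Longest linear sequence: 10 steps (1 to 19); 2, 6 and 11 are purchased.

Steps most likely to fail:

1. Step 10. What may go wrong: attack of the amide base or of liberated methoxide on silicon, oxygen transfer from the peroxide to the ester enolate, or intermolecular Claisen condensation, each of which would erode the peroxide before the dioxane ring can close. Fallback (sets out from 15, rejoins the route at 18, which closes to 19 as in step 10): the order of events is inverted so that no peroxide meets the amide base. Acetate 15 is cyclised first with LiN(SiMe3)2 (THF, −78 °C to 0 °C, acidic work-up) to the tetronic acid (5R)-5-[(4R,8E)-4,8-dimethyl-2-methylidene-10-phenyldec-8-en-1-yl]-4-hydroxy-5-methylfuran-2(5H)-one F1. The acidic enol is capped with Et3SiCl/imidazole to give silyl tetronate F2. Hydroperoxysilylation under the conditions of step 9 (the push–pull enol ether should be a poor hydrogen-atom acceptor) gives bis-silyl peroxide F3 together with its epimer at the peroxide carbon F4, separated by chromatography. 1 M aqueous HCl in THF then removes both silyl groups from F3 to give 18.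

2. Step 9. What may go wrong: unselective oxygen capture giving two C4 epimers that co-elute, competing hydrogen-atom transfer to the trisubstituted alkene, and autoxidation at the allylic–benzylic CH2. Fallback (sets out from 14, returns at 16): the peroxidation is moved one step forward, onto the free hydroxy ester. Co(thd)2, O2 and Et3SiH convert 14 into hydroxy silyl peroxide F5 and its C4 epimer F6. The intramolecular O–H···O–O hydrogen bond should make the two epimers conformationally distinct (syn versus anti 1,3-pattern), giving the polarity difference that the acetates may lack. After separation, F5 is acetylated (Ac2O, DMAP, Et3N) to give 16.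

3. Step 6. What may go wrong: slow turnover and poor facial discrimination with an unactivated aliphatic enolsilane, and retro-aldol cleavage of the tertiary aldol on work-up. Fallback (sets out from 8, returns at 14): the tertiary carbinol is taken from lactic acid by self-regeneration of the stereocentre instead of catalysis. Ketone 8 is converted with KN(SiMe3)2/PhNTf2 (THF, −78 °C) into the kinetic enol triflate F7. Stille hydroxymethylation with (tributylstannyl)methanol, Pd(PPh3)4 and LiCl gives allylic alcohol F8, and CBr4/PPh3 gives allylic bromide F9. The lithium enolate of (2S,5S)-2-tert-butyl-5-methyl-1,3-dioxolan-4-one (LiN(i-Pr)2, THF, −78 °C) is alkylated by F9 on the face anti to the tert-butyl group to give dioxolanone F10. NaOMe in MeOH opens F10 to the methyl ester 14 with the R carbinol.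

Further compounds
F1 | step 10 | (5R)-5-[(4R,8E)-4,8-dimethyl-2-methylidene-10-phenyldec-8-en-1-yl]-4-hydroxy-5-methylfuran-2(5H)-one | C/C(=C\Cc1ccccc1)CCC[C@@H](C)CC(=C)C[C@@]1(C)OC(=O)C=C1O
F2 | step 10 | (5R)-5-[(4R,8E)-4,8-dimethyl-2-methylidene-10-phenyldec-8-en-1-yl]-5-methyl-4-[(triethylsilyl)oxy]furan-2(5H)-one | C/C(=C\Cc1ccccc1)CCC[C@@H](C)CC(=C)C[C@@]1(C)OC(=O)C=C1O[Si](CC)(CC)CC
F3 | step 10 | (5R)-5-methyl-5-{(2R,4R,8E)-2,4,8-trimethyl-10-phenyl-2-[(triethylsilyl)peroxy]dec-8-en-1-yl}-4-[(triethylsilyl)oxy]furan-2(5H)-one | C/C(=C\Cc1ccccc1)CCC[C@@H](C)C[C@@](C)(OO[Si](CC)(CC)CC)C[C@@]1(C)OC(=O)C=C1O[Si](CC)(CC)CC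
F4 | step 10 | (5R)-5-methyl-5-{(2S,4R,8E)-2,4,8-trimethyl-10-phenyl-2-[(triethylsilyl)peroxy]dec-8-en-1-yl}-4-[(triethylsilyl)oxy]furan-2(5H)-one | C/C(=C\Cc1ccccc1)CCC[C@@H](C)C[C@](C)(OO[Si](CC)(CC)CC)C[C@@]1(C)OC(=O)C=C1O[Si](CC)(CC)CC
F5 | step 9 | methyl (2R,4R,6R,10E)-2-hydroxy-2,4,6,10-tetramethyl-12-phenyl-4-[(triethylsilyl)peroxy]dodec-10-enoate | C/C(=C\Cc1ccccc1)CCC[C@@H](C)C[C@@](C)(OO[Si](CC)(CC)CC)C[C@@](C)(O)C(=O)OC
F6 | step 9 | methyl (2R,4S,6R,10E)-2-hydroxy-2,4,6,10-tetramethyl-12-phenyl-4-[(triethylsilyl)peroxy]dodec-10-enoate | C/C(=C\Cc1ccccc1)CCC[C@@H](C)C[C@](C)(OO[Si](CC)(CC)CC)C[C@@](C)(O)C(=O)OC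
F7 | step 6 | (4R,8E)-4,8-dimethyl-10-phenyldeca-1,8-dien-2-yl trifluoromethanesulfonate | C/C(=C\Cc1ccccc1)CCC[C@@H](C)CC(=C)OS(=O)(=O)C(F)(F)F
F8 | step 6 | (4R,8E)-4,8-dimethyl-2-methylidene-10-phenyldec-8-en-1-ol | C/C(=C\Cc1ccccc1)CCC[C@@H](C)CC(=C)CO
F9 | step 6 | (4R,8E)-1-bromo-4,8-dimethyl-2-methylidene-10-phenyldec-8-ene | C/C(=C\Cc1ccccc1)CCC[C@@H](C)CC(=C)CBr
F10 | step 6 | (2S,5R)-2-tert-butyl-5-[(4R,8E)-4,8-dimethyl-2-methylidene-10-phenyldec-8-en-1-yl]-5-methyl-1,3-dioxolan-4-one | C/C(=C\Cc1ccccc1)CCC[C@@H](C)CC(=C)C[C@@]1(C)O[C@H](C(C)(C)C)OC1=O
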